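The route rests on cutting, in each terminal ring A, the C1–acyl bond and the C6–O bond at the same time. C1 (butyryl) and C6 (hydroxyl) sit side by side, and the C2 oxygen flanks C1. A C1–C6 aryne polarised by that oxygen can therefore take up butyric acid with oxygen at C6 and acyl at C1. Run on both arms of one molecule, the step makes two C–O and two C–C bonds on fully substituted rings. Its precursor is the tris(benzyloxy)butyrophenone ring B carrying, through two methylene bridges, two bis(benzyloxy)methylaryl units that bear trimethylsilyl at C1 and triflate at C6. Hydrogenolysis of seven benzyl ethers ends the route.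

Key step: step 11

**Remarks on the chemistry**
- Numbering: in a terminal ring A, C1 carries butyryl, C2 oxygen, C3 methyl, C4 oxygen, C5 the methylene bridge and C6 oxygen. Ring B is the central ring.
- The target has no stereocentre, so no step has to control configuration.
- The C–H borylation is run before any benzyl ether is present. The unhindered meta and para C–H bonds of a benzyl group would otherwise be borylated alongside C5.
- The arms are joined to ring B as electrophiles, after silicon and triflate are in place. No organolithium reagent then meets the ketone, no acid meets the aryl silane, and no crowded phenoxide has to choose carbon over oxygen.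

**Step 1**
Reactants: 1 2-methylresorcinol
Product: 4 2-methyl-5-(4,4,5,5-tetramethyl-1,3,2-dioxaborolan-2-yl)benzene-1,3-diol, via bis(trimethylsilyl) ether 2 (not isolated), via borylated bis(silyl) ether 3 (not isolated)
Conditions: (a) HMDS, neat, 110 °C, then evaporate; (b) B2pin2 (1.0 equiv), [Ir(OMe)(cod)]2 (1.5 mol %), dtbpy (3 mol %), THF, 80 °C; (c) MeOH, rt
Reagents that add atoms: bis(pinacolato)diboron, CC1(C)OB(B2OC(C)(C)C(C)(C)O2)OC1(C)C; hexamethyldisilazane, C[Si](C)(C)N[Si](C)(C)C (its silicon stays only in 2 and 3)
Why: Sterically governed iridium-catalysed aromatic C–H borylation should pick C5 of the resorcinol, the only ring C–H without an ortho neighbour, and on the transient silyl ethers no phenyl ring of a protecting group can compete.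

**Step 2**
Reactants: 4 boronate diol; 5 benzyl bromide
Product: 6 2-[3,5-bis(benzyloxy)-4-methylphenyl]-4,4,5,5-tetramethyl-1,3,2-dioxaborolane
Conditions: BnBr (2.3 equiv), K2CO3, DMF, rt to 50 °C
Reagents that add atoms: benzyl bromide 5, BrCc1ccccc1
Why: Twofold Williamson ether synthesis on two equivalent phenols, which a pinacol boronate tolerates under carbonate conditions.

**Step 3**
Reactants: 6 bis(benzyloxy) boronate
Product: 7 3,5-bis(benzyloxy)-4-methylphenol
Conditions: 30 % aq. H2O2, NaOH (0.1 equiv), THF, 0 °C to rt
Reagents that add atoms: hydrogen peroxide, OO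
Why: Peroxide oxidation of an arylboronic ester (1,2-shift of the aryl group from boron to oxygen) should give the phenol para to the methyl group without touching the benzyl ethers.

**Step 4**
Reactants: 7 3,5-bis(benzyloxy)-4-methylphenol
Product: 8 3,5-bis(benzyloxy)-2-bromo-4-methylphenol
Conditions: NBS (1.0 equiv), CH2Cl2, −78 °C to 0 °C
Reagents that add atoms: N-bromosuccinimide, O=C1CCC(=O)N1Br
Why: Electrophilic aromatic bromination in which the two open ring carbons are equivalent and ortho to the hydroxyl, so one equivalent at low temperature should stop after the first, deactivating substitution.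

**Step 5**
Reactants: 8 bromophenol; 9 N,N-dimethylmethyleneiminium iodide
Product: 10 3,5-bis(benzyloxy)-2-bromo-6-[(dimethylamino)methyl]-4-methylphenol
Conditions: 9 (1.3 equiv), K2CO3, CH2Cl2, rt
Reagents that add atoms: N,N-dimethylmethyleneiminium iodide 9, C=[N+](C)C.[I-]
Why: Mannich-type aminomethylation with a preformed iminium salt can only strike the last free ring carbon, ortho to the phenoxide, and it installs the future bridge carbon without acid.

**Step 6**
Reactants: 10 bromophenol Mannich base
Product: 13 3,5-bis(benzyloxy)-2-[(dimethylamino)methyl]-4-methyl-6-(trimethylsilyl)phenyl trifluoromethanesulfonate, via aryl trimethylsilyl ether 11 (not isolated), via lithium ortho-silylphenoxide 12 (not isolated)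
Conditions: (a) HMDS, THF, 65 °C, then evaporate; (b) n-BuLi (1.1 equiv), THF, −78 °C; (c) PhNTf2, −78 °C to rt; aq. NH4Cl
Reagents that add atoms: hexamethyldisilazane, C[Si](C)(C)N[Si](C)(C)C; N-phenylbis(trifluoromethanesulfonimide), O=S(=O)(N(c1ccccc1)S(=O)(=O)C(F)(F)F)C(F)(F)F; n-butyllithium, [Li]CCCC (its lithium stays only in 12)
Why: O-silylation, bromine–lithium exchange (far faster at −78 °C than deprotonation of a benzyl ether) and retro-Brook 1,3-shift of silicon from oxygen to the lithiated carbon should give the ortho-silyl phenoxide, which is triflated in the same flask by a triflyl-transfer reagent that ignores the tertiary amine.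

**Step 7**
Reactants: 13 silylaryl triflate amine
Product: 14 3,5-bis(benzyloxy)-2-(chloromethyl)-4-methyl-6-(trimethylsilyl)phenyl trifluoromethanesulfonate
Conditions: ClCO2Et (1.5 equiv), CH2Cl2, 0 °C to rt
Reagents that add atoms: ethyl chloroformate, CCOC(=O)Cl
Why: Chloroformate-induced dealkylation of a tertiary benzylamine (von Braun type), in which chloride opens the acylammonium ion at the electron-rich benzylic carbon and no acid is formed that could cleave the aryl–silicon bond.

**Step 8**
Reactants: 15 phloroglucinol; 16 butyryl chloride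
Product: 17 1-(2,4,6-trihydroxyphenyl)butan-1-one
Conditions: AlCl3 (3.5 equiv), CH2Cl2–PhNO2, 0 °C to 45 °C; aq. HCl
Reagents that add atoms: butyryl chloride 16, CCCC(Cl)=O
Why: Friedel–Crafts acylation of phloroglucinol should stop after one acyl group because the chelated ketone deactivates the ring.

**Step 9**
Reactants: 17 butyrylphloroglucinol; 5 benzyl bromide
Product: 18 1-[2,4,6-tris(benzyloxy)phenyl]butan-1-one
Conditions: BnBr (3.5 equiv), K2CO3, DMF, 70 °C
Reagents that add atoms: benzyl bromide 5, BrCc1ccccc1
Why: Threefold Williamson ether synthesis, run warm in DMF so that the two hydroxyls hydrogen-bonded to the ketone are alkylated as well.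

**Step 10**
Reactants: 18 tris(benzyloxy)butyrophenone; 14 benzylic chloride (2.3 equiv)
Product: 19 1-[2,4,6-tris(benzyloxy)-3,5-bis{[2,4-bis(benzyloxy)-3-methyl-5-(trimethylsilyl)-6-(trifluoromethylsulfonyloxy)phenyl]methyl}phenyl]butan-1-one
Conditions: AgOTf (2.5 equiv), 2,6-di-tert-butyl-4-methylpyridine (3 equiv), 4 Å molecular sieves, CH2Cl2, −40 °C to 0 °C, slow addition of 14
Reagents that add atoms: none
Why: Twofold Friedel–Crafts benzylation in which silver-assisted ionisation of 14 gives a cation stabilised by its ortho and para benzyloxy groups, the two open carbons of ring B are the best nucleophiles present because the arms are fully substituted and deactivated by triflate, and the hindered pyridine takes up the acid that would otherwise cleave the aryl–silicon bond.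

**Step 11**
Reactants: 19 bis(silylaryl triflate); 20 butyric acid
Product: 22 1-[2,4,6-tris(benzyloxy)-3,5-bis{[2,4-bis(benzyloxy)-5-butanoyl-6-hydroxy-3-methylphenyl]methyl}phenyl]butan-1-one, via bis-aryne 21 (not isolated)
Conditions: 20 (5 equiv), CsF (10 equiv), THF (0.01 M in 19), sealed vessel, 125 °C
Reagents that add atoms: butyric acid 20, CCCC(=O)O
Why: Fluoride attacks silicon at C1 and triflate departs from C6, so each arm is unmasked in turn as a C1–C6 aryne under conditions that leave ketone, ethers and methylene bridges alone. Butyrate adds through oxygen to C6, the aryl anion so formed at C1 closes onto the ester carbonyl to a four-membered alkoxide, and this opens to the ortho-acyl phenoxide, which takes up the acid proton. This is the known fluoride-induced insertion of arynes into the C–O bond of carboxylic acids, run here twice in one molecule; the product gains no ring and no stereocentre. The step needs oxygen at C6 and not at C1: the inductively withdrawing C2 benzyloxy group distorts the aryne so that C6 is the more linear, more electrophilic carbon and charge builds up at C1 next to that oxygen, while the C5 substituent opposes this only through its bulk. It also needs acyl transfer to outrun protonation, which is why an aprotic solvent, high temperature and slow release of the aryne by sparingly soluble CsF are chosen. An excess of butyrate keeps the new phenoxide and the nearby benzyloxy oxygens of ring B from competing for the aryne.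

**Step 12**
Reactants: 22 hepta-O-benzyl ether
Product: 23 1-[3,5-bis{[3-butanoyl-2,4,6-trihydroxy-5-methylphenyl]methyl}-2,4,6-trihydroxyphenyl]butan-1-one (target)
Conditions: H2 (1 atm), 10 % Pd/C, EtOAc–MeOH, rt
Reagents that add atoms: none
Why: Catalytic hydrogenolysis of seven aryl benzyl ethers under neutral conditions should leave the hydrogen-bonded aryl ketones and the acid- and base-sensitive methylene bridges untouched.

**Compound list**
1 | 2-methylresorcinol | Cc1c(O)cccc1O | starting material
2 | 2-methyl-1,3-bis(trimethylsilyloxy)benzene | Cc1c(O[Si](C)(C)C)cccc1O[Si](C)(C)C | intermediate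
3 | 2-[4-methyl-3,5-bis(trimethylsilyloxy)phenyl]-4,4,5,5-tetramethyl-1,3,2-dioxaborolane | Cc1c(O[Si](C)(C)C)cc(B2OC(C)(C)C(C)(C)O2)cc1O[Si](C)(C)C | intermediate
4 | 2-methyl-5-(4,4,5,5-tetramethyl-1,3,2-dioxaborolan-2-yl)benzene-1,3-diol | Cc1c(O)cc(B2OC(C)(C)C(C)(C)O2)cc1O | intermediate
5 | benzyl bromide | BrCc1ccccc1 | starting material
6 | 2-[3,5-bis(benzyloxy)-4-methylphenyl]-4,4,5,5-tetramethyl-1,3,2-dioxaborolane | Cc1c(OCc2ccccc2)cc(B2OC(C)(C)C(C)(C)O2)cc1OCc1ccccc1 | intermediate
7 | 3,5-bis(benzyloxy)-4-methylphenol | Cc1c(OCc2ccccc2)cc(O)cc1OCc1ccccc1 | intermediate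
8 | 3,5-bis(benzyloxy)-2-bromo-4-methylphenol | Cc1c(OCc2ccccc2)cc(O)c(Br)c1OCc1ccccc1 | intermediate
9 | N,N-dimethylmethyleneiminium iodide | C=[N+](C)C.[I-] | starting material
10 | 3,5-bis(benzyloxy)-2-bromo-6-[(dimethylamino)methyl]-4-methylphenol | CN(C)Cc1c(O)c(Br)c(OCc2ccccc2)c(C)c1OCc1ccccc1 | intermediate
11 | trimethylsilyl ether of 10 | CN(C)Cc1c(O[Si](C)(C)C)c(Br)c(OCc2ccccc2)c(C)c1OCc1ccccc1 | intermediate
12 | lithium 3,5-bis(benzyloxy)-2-[(dimethylamino)methyl]-4-methyl-6-(trimethylsilyl)phenoxide | [Li+].CN(C)Cc1c([O-])c([Si](C)(C)C)c(OCc2ccccc2)c(C)c1OCc1ccccc1 | intermediate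
13 | 3,5-bis(benzyloxy)-2-[(dimethylamino)methyl]-4-methyl-6-(trimethylsilyl)phenyl trifluoromethanesulfonate | CN(C)Cc1c(OS(=O)(=O)C(F)(F)F)c([Si](C)(C)C)c(OCc2ccccc2)c(C)c1OCc1ccccc1 | intermediate
14 | 3,5-bis(benzyloxy)-2-(chloromethyl)-4-methyl-6-(trimethylsilyl)phenyl trifluoromethanesulfonate | ClCc1c(OS(=O)(=O)C(F)(F)F)c([Si](C)(C)C)c(OCc2ccccc2)c(C)c1OCc1ccccc1 | intermediate
15 | phloroglucinol | Oc1cc(O)cc(O)c1 | starting material
16 | butyryl chloride | CCCC(Cl)=O | starting material
17 | 1-(2,4,6-trihydroxyphenyl)butan-1-one | CCCC(=O)c1c(O)cc(O)cc1O | intermediate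
18 | 1-[2,4,6-tris(benzyloxy)phenyl]butan-1-one | CCCC(=O)c1c(OCc2ccccc2)cc(OCc2ccccc2)cc1OCc1ccccc1 | intermediate
19 | central tris(benzyloxy) ketone with two 2-(trimethylsilyl)aryl triflate arms (precursor of the key step) | CCCC(=O)c1c(OCc2ccccc2)c(Cc2c(OCc3ccccc3)c(C)c(OCc3ccccc3)c([Si](C)(C)C)c2OS(=O)(=O)C(F)(F)F)c(OCc2ccccc2)c(Cc2c(OCc3ccccc3)c(C)c(OCc3ccccc3)c([Si](C)(C)C)c2OS(=O)(=O)C(F)(F)F)c1OCc1ccccc1 | intermediate
20 | butyric acid | CCCC(=O)O | starting material
21 | bis-aryne (drawn with both C1–C6 triple bonds; in the flask they are unmasked one after the other) | CCCC(=O)c1c(OCc2ccccc2)c(CC2=C(OCc3ccccc3)C(C)=C(OCc3ccccc3)C#C2)c(OCc2ccccc2)c(CC2=C(OCc3ccccc3)C(C)=C(OCc3ccccc3)C#C2)c1OCc1ccccc1 | intermediate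
22 | hepta-O-benzyl ether of the target with free C6 hydroxyls (product of the key step) | CCCC(=O)c1c(OCc2ccccc2)c(Cc2c(OCc3ccccc3)c(C)c(OCc3ccccc3)c(C(=O)CCC)c2O)c(OCc2ccccc2)c(Cc2c(OCc3ccccc3)c(C)c(OCc3ccccc3)c(C(=O)CCC)c2O)c1OCc1ccccc1 | intermediate
23 | CNP0296563.0 | CCCC(=O)c1c(O)c(C)c(O)c(Cc2c(O)c(Cc3c(O)c(C)c(O)c(C(=O)CCC)c3O)c(O)c(C(=O)CCC)c2O)c1O | target

**Step count**
- Total step count: 12.
- Longest linear sequence: 10 (steps 1–7, 10, 11, 12).

**Steps most likely to fail**

1. **Step 11.**
   - What may go wrong: the aryl anion at C1 is protonated before the acyl group migrates, so the acid is only O-arylated. A benzyloxy oxygen of ring B, which can reach C6 through a six-membered arrangement, may capture the aryne. One arm may follow the wanted course while the other does not.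
   - Fallback (from 19, back at 22): the C–O and the C–C bond are made one after the other.
   - The aryne is released with CsF in acetonitrile at room temperature in the presence of 20. These conditions are known to stop at plain O-arylation of a carboxylic acid, and should give the bis(aryl butanoate) F1 with hydrogen at C1.
   - C1 is then the only open carbon on an activated ring. It is acylated in a Friedel–Crafts reaction with the mixed anhydride made from 20 and trifluoroacetic anhydride, giving the diketone diester F2.
   - K2CO3 in methanol removes the two aryl esters and gives 22.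

2. **Step 10.**
   - What may go wrong: the second alkylation of the crowded ring B stalls, the cation is intercepted by an ether or ketone oxygen, or silicon is lost through ipso attack if acid builds up.
   - Fallback (from 18 and 14, back at 19): electrophilic substitution is replaced by cross-coupling.
   - Compound 18 is iodinated at both open carbons with N-iodosuccinimide and catalytic trifluoroacetic acid to the diiodide F3.
   - Compound 14 is converted with zinc dust and LiCl in THF to the benzylic zinc chloride F4.
   - A twofold Negishi coupling (Pd(OAc)2, SPhos, THF) joins them. The carbon–iodine bonds should add to zerovalent palladium well before the triflates, which are shielded on both sides.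

3. **Step 6.**
   - What may go wrong: the aryllithium is protonated, or held by the neighbouring amine, before silicon migrates. The phenoxide, shielded by silicon on one side and the aminomethyl group on the other, may also be triflated too slowly.
   - Fallback (from 8, back at 13): silicon is brought in before the aminomethyl group.
   - Compound 8 is silylated on oxygen with HMDS to the silyl ether F5.
   - n-BuLi at −78 °C followed by an NH4Cl quench gives the ortho-silylphenol F6.
   - Aminomethylation with 9 at the last free carbon gives the Mannich base F7.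
   - The isolated phenol is triflated as its sodium salt (NaH, PhNTf2, THF) to 13.

**Further compounds**
F1 | step 11 | bis(aryl butanoate), hydrogen at C1 of both arms | CCCC(=O)c1c(OCc2ccccc2)c(Cc2c(OCc3ccccc3)c(C)c(OCc3ccccc3)cc2OC(=O)CCC)c(OCc2ccccc2)c(Cc2c(OCc3ccccc3)c(C)c(OCc3ccccc3)cc2OC(=O)CCC)c1OCc1ccccc1
F2 | step 11 | diketone diester, butanoyl at C1 and butanoate at C6 of both arms | CCCC(=O)c1c(OCc2ccccc2)c(Cc2c(OCc3ccccc3)c(C)c(OCc3ccccc3)c(C(=O)CCC)c2OC(=O)CCC)c(OCc2ccccc2)c(Cc2c(OCc3ccccc3)c(C)c(OCc3ccccc3)c(C(=O)CCC)c2OC(=O)CCC)c1OCc1ccccc1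
F3 | step 10 | 1-[2,4,6-tris(benzyloxy)-3,5-diiodophenyl]butan-1-one | CCCC(=O)c1c(OCc2ccccc2)c(I)c(OCc2ccccc2)c(I)c1OCc1ccccc1
F4 | step 10 | benzylic zinc chloride from 14 | Cl[Zn]Cc1c(OS(=O)(=O)C(F)(F)F)c([Si](C)(C)C)c(OCc2ccccc2)c(C)c1OCc1ccccc1
F5 | step 6 | [3,5-bis(benzyloxy)-2-bromo-4-methylphenoxy]trimethylsilane | Cc1c(OCc2ccccc2)cc(O[Si](C)(C)C)c(Br)c1OCc1ccccc1
F6 | step 6 | 3,5-bis(benzyloxy)-4-methyl-2-(trimethylsilyl)phenol | Cc1c(OCc2ccccc2)cc(O)c([Si](C)(C)C)c1OCc1ccccc1
F7 | step 6 | 3,5-bis(benzyloxy)-2-[(dimethylamino)methyl]-4-methyl-6-(trimethylsilyl)phenol | CN(C)Cc1c(O)c([Si](C)(C)C)c(OCc2ccccc2)c(C)c1OCc1ccccc1
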